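The constants were chosen freely.

Follow the leaving ligand through these flasks, starting with elm.

    substrate ⇌ intermediate + leaving ligand (K1 = 1.7 × 10⁻⁴ M, k1 = 0.22 s⁻¹, Ea1 = 73.0 kJ mol⁻¹, ΔH1 = −15.0 kJ mol⁻¹)
    partner + intermediate → target (k2 = 680 M⁻¹ s⁻¹, Ea2 = 43.0 kJ mol⁻¹)
    target ⇌ isomer of the product (K3 = 7.0, k3 = 0.11 s⁻¹, Ea3 = 78.0 kJ mol⁻¹, ΔH3 = −41.0 kJ mol⁻¹)
    solid reagent ⇌ partner, rate k4*(cs4 - [partner]) while solid is left; crystals form when [partner] > cs4 (cs4 = 3.0 mM, k4 = 2.5 s⁻¹)
    (constants at 50 °C)

the same everywhere: substrate 16 mM; solid reagent 17.6 mM; time 8.0 s

| charge | remark | temperature |
|---|---|---|
| maple | at 50 °C until 2.5 s, from then on at 20 °C |  |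
| elm |  | 50 °C |
| alder |  | 20 °C |

- given per volume of solution although it is solid: solid reagent
- at 50 °C the constants are as listed, elsewhere as the activation energies and enthalpies make them
- at the start none of the solid reagent is in solution

- the flask with the highest amount of target, in percent of the substrate charged ("all alike" if they lie within 1.5 percentage points) (maple / elm / alder / all alike)
- final target, as a percentage of the substrate charged, in maple
- final target, as a percentage of the substrate charged, in elm
- final target, as a percentage of the substrate charged, in alder

I wrote L for the concentration of leaving ligand in elm, at 50 °C. An intermediate there had two ways on: capture by partner, or return to substrate with a ligand. I held partner at its solubility, because dissolution begins at 7.50 mM s⁻¹, faster than the 3.52 mM s⁻¹ at which substrate first ionises. Capture constant times solubility times equilibrium constant, over the forward constant of the first step, gave Lh = 1.58 mM, which I named the half-capture ligand level: the ligand concentration at which an intermediate is as likely to return as to be captured. This is the common-ion effect in one number, and the captured share is Lh/(Lh + L).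

With substrate held at a steady value S, ligand grows at the forward constant times S times that share. Integrated, L plus L squared over twice Lh equals the forward constant times S times the time. I solved two extreme versions. With substrate staying at its full charge, L reached 7.98 mM. With substrate sitting from the start at what that leaves, 8.02 mM, L reached 5.28 mM, which is lower. The real substrate should lie between those two levels, so I expected the real L between these two results.

Since L runs past Lh, it grows roughly as the square root of time, and such a curve averages 0.667 of its end value. I therefore put the average substrate, the charge minus that fraction of L, back into the equation. The upper result as starting value gave 6.28 mM, and one more round gave 6.67 mM. For the same curve the mean age of what was formed is 5.33 s. Counting the released ligand as target formed, which sets aside the free intermediate, and letting target leak to its isomer at the forward 0.11 s⁻¹ for that age, which sets aside the return step, I committed to 23.2% of target in elm.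

The forecast named elm, with 23% (20.5% to 26%) in elm, 20.5% (18% to 23.5%) in maple and 9.2% (8% to 10.5%) in alder, noting that “the released ligand increasingly returns the intermediate to substrate”.

Elm gave 23.3%, above maple at 19.1% and alder at 6.71%. The leaving ligand in elm read 6.16 mM at 8.00 s, a little below my 6.67 mM. At that reading Lh puts the captured share in elm at 20.4%. In alder, at 20 °C, the same expression with the cold constants gives Lh = 8.75 mM, above the 1.54 mM of ligand that alder held at 8.00 s, which puts the captured share in alder at 85.0%.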